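24 = target, chromene numbering O1, C2, C3, C4, C4a, C5–C8, C8a; ring A = carbocycle, ring B = pyranone. 24 ⇐ 21 by ligand-controlled copper hydride 1,4-reduction of the 4-pyranone C2=C3 (sets C2); 21 ⇐ 20 by Dieckmann closure of ring A (C5–C6 bond).
20 ⇐ 16 + 2-methoxypropene: thermal acylketene formation and hetero-[4+2] cycloaddition that forms C3–C4 and O1–C2 of ring B in one operation, then loss of MeOH.
Enabling feature: ring B is a 2,3-dihydro-4H-pyran-4-one whose O1–C8a=C4a–C4(=O) vinylogous ester is the retron of an α-oxoketene [4+2]; C4a also carries C5 at the carboxyl level, so on the open chain C8a is the only ketone conjugated to the ketene and O1 is fixed (on closed ring A the C5 and C8a oxygens would compete).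
16 ⇐ malonate 13 + acid chloride of the C8a arm; C7 ketone ⇐ acid chloride + homoprenyl Grignard reagent; quaternary C8 ⇐ asymmetric phase-transfer geranylation of the mixed α-methylmalonate 5.
Ring order: ring B (step 7), then ring A (step 8); stereocentres: C8 in step 3, C2 in step 9.

Key step: step 7

Assumption: the sense of induction in steps 3 and 9 is taken from the accepted models for these catalyst classes; if a first run shows the opposite sense, the antipodal catalyst or ligand is used and nothing else changes.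

Step 1
Reactants: 1 2,2,5-trimethyl-1,3-dioxane-4,6-dione; 2 tert-butanol
Product: 3 3-(tert-butoxy)-2-methyl-3-oxopropanoic acid (racemic)
Conditions: tBuOH (neat), reflux
Reagents that add atoms: none
Why: Alcoholysis of the cyclic acylal by tert-butanol (ring opening with loss of acetone) should give the malonic half ester, whose methine carbon is configurationally labile and is carried as the racemate.

Step 2
Reactants: 3 3-(tert-butoxy)-2-methyl-3-oxopropanoic acid; 4 2,2-diphenylethanol
Product: 5 1-tert-butyl 3-(2,2-diphenylethyl) 2-methylpropanedioate (racemic)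
Conditions: EDC·HCl, DMAP (cat.), CH2Cl2, 0 °C to rt
Reagents that add atoms: none
Why: Carbodiimide (Steglich-type) esterification of the free acid with the primary alcohol should give the mixed diester, whose two unlike ester groups serve the asymmetric alkylation and the later selective cleavages, and no stereocentre is set.

Step 3
Reactants: 5 1-tert-butyl 3-(2,2-diphenylethyl) 2-methylpropanedioate; 6 geranyl bromide
Product: 7 1-tert-butyl 3-(2,2-diphenylethyl) (2S)-2-[(2E)-3,7-dimethylocta-2,6-dien-1-yl]-2-methylpropanedioate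
Conditions: (S,S)-N-spiro bis(binaphthyl)ammonium bromide with 3,4,5-trifluorophenyl groups at the 3,3'-positions (5 mol %), 50% aq. KOH, toluene, −40 °C
Reagents that add atoms: none
Why: Asymmetric phase-transfer alkylation, in which the chiral ammonium cation pairs with the malonate enolate, the size difference between the tert-butyl and 2,2-diphenylethyl esters fixes how the enolate sits in the binaphthyl pocket, and SN2 attack on the primary allylic bromide from the open face should set the quaternary stereocentre as (S) with the (E)-olefin retained.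

Step 4
Reactants: 7 1-tert-butyl 3-(2,2-diphenylethyl) (2S)-2-[(2E)-3,7-dimethylocta-2,6-dien-1-yl]-2-methylpropanedioate
Product: 8 (2S,4E)-2-(tert-butoxycarbonyl)-2,5,9-trimethyldeca-4,8-dienoic acid
Conditions: 1 M KOH, MeOH, rt to 40 °C; then 1 M HCl, 0 °C
Reagents that add atoms: potassium hydroxide (hydroxide oxygen), [K+].[OH-]
Why: Saponification (BAc2) should cleave only the primary ester because the tert-butyl ester is shielded, and the quaternary stereocentre has no α-hydrogen and cannot be scrambled.

Step 5
Reactants: 8 (2S,4E)-2-(tert-butoxycarbonyl)-2,5,9-trimethyldeca-4,8-dienoic acid; 9 5-bromo-2-methylpent-2-ene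
Product: 12 tert-butyl (2S)-2-[(2E)-3,7-dimethylocta-2,6-dien-1-yl]-2,7-dimethyl-3-oxooct-6-enoate, via acid chloride 10 (not isolated), via homoprenylmagnesium bromide 11 (not isolated)
Conditions: 1-chloro-N,N,2-trimethylprop-1-en-1-amine, CH2Cl2, 0 °C to rt; then 11 (from 9, Mg, THF), CuI (10 mol %), THF, −78 to −30 °C
Reagents that add atoms: none
Why: Neutral acid chloride formation with the α-chloroenamine avoids HCl so that the geranyl olefins and the tert-butyl ester survive, and copper-catalysed acylation of the Grignard reagent at low temperature should stop at the hindered α-quaternary ketone, the stereocentre being untouched.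

Step 6
Reactants: 12 tert-butyl (2S)-2-[(2E)-3,7-dimethylocta-2,6-dien-1-yl]-2,7-dimethyl-3-oxooct-6-enoate; 13 tert-butyl methyl propanedioate
Product: 16 1-tert-butyl 3-methyl 2-{(2S)-2-[(2E)-3,7-dimethylocta-2,6-dien-1-yl]-2,7-dimethyl-3-oxooct-6-enoyl}propanedioate, via trimethylsilyl ester 14 (not isolated), via acid chloride 15 (not isolated)
Conditions: Me3SiOTf, 2,6-lutidine, CH2Cl2, 0 °C; (COCl)2, DMF (cat.), 0 °C to rt; then 13, MgCl2, Et3N, MeCN, 0 °C to rt; dilute HCl work-up
Reagents that add atoms: none
Why: Silyl triflate-induced loss of isobutene gives the silyl ester without protic acid, oxalyl chloride converts it to an acid chloride that cannot form a ketene, and Claisen-type C-acylation of the magnesium-chelated malonate enolate should give the enolised acylmalonate without isolation of the decarboxylation-prone β-keto acid, no fixed stereocentre being formed at the enolised malonyl carbon.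

Step 7
Reactants: 16 1-tert-butyl 3-methyl 2-{(2S)-2-[(2E)-3,7-dimethylocta-2,6-dien-1-yl]-2,7-dimethyl-3-oxooct-6-enoyl}propanedioate; 17 2-methoxypropene
Product: 20 methyl 6-methyl-4-oxo-2-[(7R,9E)-2,7,10,14-tetramethyl-6-oxopentadeca-2,9,13-trien-7-yl]-4H-pyran-3-carboxylate, via acylketene 18 (not isolated), via ketal cycloadduct 19 (not isolated)
Conditions: 17 (20 equiv), toluene, sealed tube, 105 °C; then PPTS (10 mol %), 60 °C
Reagents that add atoms: none
Why: On heating, the enolised β-keto tert-butyl ester of 16 should lose tert-butanol in a retro-ene-type elimination to give acyl(methoxycarbonyl)ketene 18, the known thermal behaviour of β-keto tert-butyl esters. Ketene 18 then acts as a 1-oxadiene (O=C8a–C4a=C4=O) in an inverse-demand hetero-Diels–Alder reaction with 2-methoxypropene, the CH2 terminus bonding to the ketene carbon (C3–C4) and the ketone oxygen to the oxocarbenium carbon (O1–C2); the closest known reaction type is the [4+2] cycloaddition of α-oxoketenes with enol ethers to 2-alkoxy-2,3-dihydro-4H-pyran-4-ones. Ring B closes in the [4+2] mode (in the stepwise limit a 6-(enolendo)-exo-trig O-closure of the zwitterion), and acid-catalysed loss of methanol from ketal 19 gives the 4-pyranone 20, so the uncontrolled ketal carbon is erased and C2 is left trigonal for the later reduction. No stereocentre is set, and the quaternary centre has no α-hydrogen and is not touched. The step needs selectivity for the ketone oxygen over the ester oxygen as diene terminus and for intermolecular capture over internal reactions of the ketene (C7 ketone enol, geranyl olefin): C8a is the only ketone conjugated to the ketene because C7 is insulated by the quaternary carbon, closure through the ester oxygen would give a reversible ketene-acetal adduct whereas the ketone adduct drains irreversibly into the 4-pyranone, and the nucleophilic enol ether is used in large excess. Run on the open chain, the step therefore fixes which oxygen becomes O1, a choice that would be ambiguous between the C5 and C8a oxygens once ring A is closed.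

Step 8
Reactants: 20 methyl 6-methyl-4-oxo-2-[(7R,9E)-2,7,10,14-tetramethyl-6-oxopentadeca-2,9,13-trien-7-yl]-4H-pyran-3-carboxylate
Product: 21 (8R)-8-[(2E)-3,7-dimethylocta-2,6-dien-1-yl]-5-hydroxy-2,8-dimethyl-6-(3-methylbut-2-en-1-yl)-4H-chromene-4,7(8H)-dione
Conditions: LiN(SiMe3)2 (2.5 equiv), THF, −78 to 0 °C; then 0.5 M HCl, 0 °C
Reagents that add atoms: none
Why: Dieckmann (intramolecular Claisen) condensation, in which the only enolisable α-carbon of the C7 ketone (C6, the other side being quaternary) should attack the pyranone ester in a six-membered closure and the strongly acidic vinylogous acid product is deprotonated at once, which drives the reaction, C6 ending trigonal and C8 being unaffected.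

Step 9
Reactants: 21 (8R)-8-[(2E)-3,7-dimethylocta-2,6-dien-1-yl]-5-hydroxy-2,8-dimethyl-6-(3-methylbut-2-en-1-yl)-4H-chromene-4,7(8H)-dione
Product: 24 (2S,8R)-8-[(2E)-3,7-dimethylocta-2,6-dien-1-yl]-5-hydroxy-2,8-dimethyl-6-(3-methylbut-2-en-1-yl)-2,3-dihydro-4H-chromene-4,7(8H)-dione, via silyl ether 22 (not isolated), via silylated ketone 23 (not isolated)
Conditions: Cu(OAc)2 (5 mol %), (R)-DTBM-SEGPHOS (5.5 mol %), (EtO)2MeSiH (3 equiv), tBuOH (1.5 equiv), toluene, 0 °C to rt; then aq. citric acid, THF, 0 °C
Reagents that add atoms: none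
Why: Ligand-controlled asymmetric conjugate reduction with a bisphosphine copper hydride, as known for 2-alkyl-4H-chromen-4-ones, in which the acidic enol OH is first silylated in the flask, hydride is delivered to C2 (the only unhindered β-carbon, C5 and C8a being tetrasubstituted) from the face selected by the ligand to set C2 as (S) without useful bias from the remote C8 centre, and tert-butanol protonates the copper enolate at once so that it cannot open ring B.

Compound list
1 | 2,2,5-trimethyl-1,3-dioxane-4,6-dione | CC1C(=O)OC(C)(C)OC1=O | starting material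
2 | tert-butanol | CC(C)(C)O | starting material
3 | 3-(tert-butoxy)-2-methyl-3-oxopropanoic acid (racemic) | CC(C(=O)O)C(=O)OC(C)(C)C | intermediate
4 | 2,2-diphenylethanol | OCC(c1ccccc1)c1ccccc1 | starting material
5 | 1-tert-butyl 3-(2,2-diphenylethyl) 2-methylpropanedioate (racemic) | CC(C(=O)OC(C)(C)C)C(=O)OCC(c1ccccc1)c1ccccc1 | intermediate
6 | geranyl bromide, (2E)-1-bromo-3,7-dimethylocta-2,6-diene | CC(C)=CCC/C(C)=C/CBr | starting material
7 | 1-tert-butyl 3-(2,2-diphenylethyl) (2S)-2-[(2E)-3,7-dimethylocta-2,6-dien-1-yl]-2-methylpropanedioate | CC(C)=CCC/C(C)=C/C[C@@](C(=O)OC(C)(C)C)(C)C(=O)OCC(c1ccccc1)c1ccccc1 | intermediate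
8 | (2S,4E)-2-(tert-butoxycarbonyl)-2,5,9-trimethyldeca-4,8-dienoic acid | CC(C)=CCC/C(C)=C/C[C@@](C(=O)OC(C)(C)C)(C)C(=O)O | intermediate
9 | 5-bromo-2-methylpent-2-ene | CC(C)=CCCBr | starting material
10 | tert-butyl (2R,4E)-2-(chlorocarbonyl)-2,5,9-trimethyldeca-4,8-dienoate | CC(C)=CCC/C(C)=C/C[C@@](C(=O)OC(C)(C)C)(C)C(Cl)=O | intermediate (not isolated)
11 | (4-methylpent-3-en-1-yl)magnesium bromide | CC(C)=CCC[Mg]Br | intermediate (not isolated)
12 | tert-butyl (2S)-2-[(2E)-3,7-dimethylocta-2,6-dien-1-yl]-2,7-dimethyl-3-oxooct-6-enoate | CC(C)=CCC/C(C)=C/C[C@@](C(=O)OC(C)(C)C)(C)C(=O)CCC=C(C)C | intermediate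
13 | tert-butyl methyl propanedioate | COC(=O)CC(=O)OC(C)(C)C | starting material
14 | trimethylsilyl (2S)-2-[(2E)-3,7-dimethylocta-2,6-dien-1-yl]-2,7-dimethyl-3-oxooct-6-enoate | CC(C)=CCC/C(C)=C/C[C@@](C(=O)O[Si](C)(C)C)(C)C(=O)CCC=C(C)C | intermediate (not isolated)
15 | (2S)-2-[(2E)-3,7-dimethylocta-2,6-dien-1-yl]-2,7-dimethyl-3-oxooct-6-enoyl chloride | CC(C)=CCC/C(C)=C/C[C@@](C(Cl)=O)(C)C(=O)CCC=C(C)C | intermediate (not isolated)
16 | 1-tert-butyl 3-methyl 2-{(2S)-2-[(2E)-3,7-dimethylocta-2,6-dien-1-yl]-2,7-dimethyl-3-oxooct-6-enoyl}propanedioate (enolised; malonyl carbon not defined) | CC(C)=CCC/C(C)=C/C[C@@](C(=O)C(C(=O)OC)C(=O)OC(C)(C)C)(C)C(=O)CCC=C(C)C | intermediate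
17 | 2-methoxypropene | COC(C)=C | starting material
18 | methyl (4S)-4-[(2E)-3,7-dimethylocta-2,6-dien-1-yl]-4,9-dimethyl-3,5-dioxo-2-(oxomethylidene)dec-8-enoate | CC(C)=CCC/C(C)=C/C[C@@](C(=O)C(C(=O)OC)=C=O)(C)C(=O)CCC=C(C)C | intermediate (not isolated)
19 | methyl 6-methoxy-6-methyl-4-oxo-2-[(7R,9E)-2,7,10,14-tetramethyl-6-oxopentadeca-2,9,13-trien-7-yl]-5,6-dihydro-4H-pyran-3-carboxylate (both configurations at the ketal carbon) | CC(C)=CCC/C(C)=C/C[C@@](C1=C(C(=O)OC)C(=O)CC(C)(OC)O1)(C)C(=O)CCC=C(C)C | intermediate (not isolated)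
20 | methyl 6-methyl-4-oxo-2-[(7R,9E)-2,7,10,14-tetramethyl-6-oxopentadeca-2,9,13-trien-7-yl]-4H-pyran-3-carboxylate | CC(C)=CCC/C(C)=C/C[C@@](C1=C(C(=O)OC)C(=O)C=C(C)O1)(C)C(=O)CCC=C(C)C | intermediate
21 | (8R)-8-[(2E)-3,7-dimethylocta-2,6-dien-1-yl]-5-hydroxy-2,8-dimethyl-6-(3-methylbut-2-en-1-yl)-4H-chromene-4,7(8H)-dione | CC(C)=CCC/C(C)=C/C[C@@]1(C)C(=O)C(CC=C(C)C)=C(O)C2=C1OC(C)=CC2=O | intermediate
22 | (8R)-5-{[diethoxy(methyl)silyl]oxy}-8-[(2E)-3,7-dimethylocta-2,6-dien-1-yl]-2,8-dimethyl-6-(3-methylbut-2-en-1-yl)-4H-chromene-4,7(8H)-dione | CC(C)=CCC/C(C)=C/C[C@@]1(C)C(=O)C(CC=C(C)C)=C(O[Si](C)(OCC)OCC)C2=C1OC(C)=CC2=O | intermediate (not isolated)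
23 | (2S,8R)-5-{[diethoxy(methyl)silyl]oxy}-8-[(2E)-3,7-dimethylocta-2,6-dien-1-yl]-2,8-dimethyl-6-(3-methylbut-2-en-1-yl)-2,3-dihydro-4H-chromene-4,7(8H)-dione | CC(C)=CCC/C(C)=C/C[C@@]1(C)C(=O)C(CC=C(C)C)=C(O[Si](C)(OCC)OCC)C2=C1O[C@@H](C)CC2=O | intermediate (not isolated)
24 | (2S,8R)-8-[(2E)-3,7-dimethylocta-2,6-dien-1-yl]-5-hydroxy-2,8-dimethyl-6-(3-methylbut-2-en-1-yl)-2,3-dihydro-4H-chromene-4,7(8H)-dione | CC(C)=CCC/C(C)=C/C[C@@]1(C)C(=O)C(CC=C(C)C)=C(O)C2=C1O[C@@H](C)CC2=O | target

Total step count: 9. Longest linear sequence: 9 steps (1 to 24; the route is fully linear).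

Steps most likely to fail

Step 9. After hydride transfer, the copper enolate can expel the C8a enolate oxygen (E1cB, equivalent to an oxa-6π ring opening of the 2H-pyran-4-olate). Reclosure is not face-selective, so C2 configuration would be lost, and the freed enone can be reduced further. Hydride transfer to the silylated vinylogous system may also be slow, and facial discrimination on a pyranone that is not benzo-fused may be weaker than on chromones. The fallback sets out from 21 and returns at 24. Reduction without a chiral ligand, using [(Ph3P)CuH]6 in wet toluene, should give 24 together with its C2 epimer, the (2R,8R)-dihydrochromenedione F7. The two are diastereomers (C8 is fixed) and are separated by preparative HPLC. F7 is recycled by brief exposure to DBU in THF, which equilibrates C2 through the ring-opened crotonoyl dienone F8 (retro-oxa-Michael/oxa-Michael), followed by a new separation.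

Step 7. The ketene may close through the ester oxygen, or be captured internally ([2+2] addition to the geranyl 2,3-olefin, O-acylation by the C7 ketone enol), or dimerise, and methanol loss from the cycloadduct may be incomplete. The fallback sets out from 16 and returns at 20, building the pyranone by enamine acylation instead of cycloaddition. Heating 16 in wet toluene hydrates ketene 18 to the acylmalonic half acid F1, which loses CO2 to give the methyl β-keto ester F2. Condensation with pyrrolidine (cat. AcOH, water separator) at the ester-activated C8a ketone gives the enamino ester F3. Diketene acylates the enamine carbon to the acetoacetyl enaminone F4, which on warming cyclises through the acetyl enol oxygen with loss of pyrrolidine to 20 (known enamine–diketene synthesis of 4-pyranones). The ring connectivity is then fixed by the order of bond formation and no longer by a choice between carbonyl oxygens.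

Step 8. The base may deprotonate the pyranone 2-methyl group and cause intermolecular condensation, liberated methoxide may cleave the chain at the quaternary carbon (retro-Claisen), or base may add to the pyranone. The fallback sets out from 20 and returns at 21, closing ring A with an acid chloride under soft enolisation instead of an ester under strong base. SN2 demethylation of the ester with LiI (EtOAc, reflux; acidic work-up) gives the pyranone carboxylic acid F5. 1-Chloro-N,N,2-trimethylprop-1-en-1-amine converts it to the acid chloride F6. MgBr2·OEt2 and iPr2NEt in CH2Cl2 then enolise the C7 ketone toward C6 and bring about intramolecular C-acylation to 21 with no alkoxide present.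

Further compounds
F1 | step 7 | 2-{(2S)-2-[(2E)-3,7-dimethylocta-2,6-dien-1-yl]-2,7-dimethyl-3-oxooct-6-enoyl}-3-methoxy-3-oxopropanoic acid (not isolated) | CC(C)=CCC/C(C)=C/C[C@@](C(=O)C(C(=O)OC)C(O)=O)(C)C(=O)CCC=C(C)C
F2 | step 7 | methyl (4S)-4-[(2E)-3,7-dimethylocta-2,6-dien-1-yl]-4,9-dimethyl-3,5-dioxodec-8-enoate | CC(C)=CCC/C(C)=C/C[C@@](C(=O)CC(=O)OC)(C)C(=O)CCC=C(C)C
F3 | step 7 | methyl (4R)-4-[(2E)-3,7-dimethylocta-2,6-dien-1-yl]-4,9-dimethyl-5-oxo-3-(pyrrolidin-1-yl)deca-2,8-dienoate | CC(C)=CCC/C(C)=C/C[C@@](C(=CC(=O)OC)N1CCCC1)(C)C(=O)CCC=C(C)C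
F4 | step 7 | methyl (4R)-4-[(2E)-3,7-dimethylocta-2,6-dien-1-yl]-4,9-dimethyl-5-oxo-2-(3-oxobutanoyl)-3-(pyrrolidin-1-yl)deca-2,8-dienoate (not isolated) | CC(C)=CCC/C(C)=C/C[C@@](C(N1CCCC1)=C(C(=O)OC)C(=O)CC(C)=O)(C)C(=O)CCC=C(C)C
F5 | step 8 | 6-methyl-4-oxo-2-[(7R,9E)-2,7,10,14-tetramethyl-6-oxopentadeca-2,9,13-trien-7-yl]-4H-pyran-3-carboxylic acid | CC(C)=CCC/C(C)=C/C[C@@](C1=C(C(=O)O)C(=O)C=C(C)O1)(C)C(=O)CCC=C(C)C
F6 | step 8 | 6-methyl-4-oxo-2-[(7R,9E)-2,7,10,14-tetramethyl-6-oxopentadeca-2,9,13-trien-7-yl]-4H-pyran-3-carbonyl chloride | CC(C)=CCC/C(C)=C/C[C@@](C1=C(C(Cl)=O)C(=O)C=C(C)O1)(C)C(=O)CCC=C(C)C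
F7 | step 9 | (2R,8R)-8-[(2E)-3,7-dimethylocta-2,6-dien-1-yl]-5-hydroxy-2,8-dimethyl-6-(3-methylbut-2-en-1-yl)-2,3-dihydro-4H-chromene-4,7(8H)-dione | CC(C)=CCC/C(C)=C/C[C@@]1(C)C(=O)C(CC=C(C)C)=C(O)C2=C1O[C@H](C)CC2=O
F8 | step 9 | (6R)-4-[(2E)-but-2-enoyl]-6-[(2E)-3,7-dimethylocta-2,6-dien-1-yl]-3,5-dihydroxy-6-methyl-2-(3-methylbut-2-en-1-yl)cyclohexa-2,4-dien-1-one | CC(C)=CCC/C(C)=C/C[C@@]1(C)C(=O)C(CC=C(C)C)=C(O)C(C(=O)/C=C/C)=C1O
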